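**Retrosynthetic overview**
1. The target comes from MnO2 oxidation of a C3 allylic carbinol. The ten-membered ring is closed last, at C2–C3, by a Nozaki–Hiyama–Kishi reaction of a (Z)-vinyl iodide with a C3 aldehyde.
2. C4/C15 come from enamine-catalysed hydroxymethylation of that aldehyde. The C8–O(angelate) bond comes from an invertive Mitsunobu reaction on the 8-epi alcohol.
3. C7–C8 comes from a zinc Barbier union of a six-carbon hydroxy aldehyde (C8–C10, C14, C1, C2) with a 3-(bromomethyl)butenolide. This step also unveils the α-methylene lactone.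
4. Key disconnection: the lactone C6–O bond, made by a new catalytic enantioselective 1,4-bromolactonisation of an achiral 2-methylene-3-enoic acid. It builds the lactone ring, sets C6 (which relays to C7 and C8) and installs the allylic bromide.
5. C10–O comes from Sharpless epoxidation of an enynol. Ring order: five-membered lactone first, ten-membered carbocycle last.

Locants C1–C15 are the germacrane numbers of the target:
- C1=C2 alkene, C3 ketone, C4 (bears C15H2OH), C5
- C6 (lactone O–CH), C7, C8 (O-angelate), C9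
- C10 (carbinol, bears C14H3), C11=C13, C12 (lactone C=O)

Assumption: the target is made and drawn as the open (Z)-γ-hydroxy enone of the given SMILES; a possible ring–chain equilibrium with its 3,10-hemiketal is ignored.

Step 1
Reactants: 1 (2E)-3-methylpent-2-en-4-yn-1-ol
Product: 2 [(2S,3S)-3-ethynyl-3-methyloxiran-2-yl]methanol
Conditions: Ti(OiPr)4 (10 mol %), L-(+)-diethyl tartrate (12 mol %), t-BuOOH (2 equiv), 4 Å MS, CH2Cl2, −20 °C
Reagents that add atoms: tert-butyl hydroperoxide CC(C)(C)OO
Why: Katsuki–Sharpless asymmetric epoxidation: the allylic OH binds the titanium tartrate complex and L-(+)-tartrate delivers oxygen to the alkene face that gives the (2S,3S)-epoxide (same sense as for geraniol), which fixes the future C10–O bond and the C10 configuration while the alkyne is untouched.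

Step 2
Reactants: 2 [(2S,3S)-3-ethynyl-3-methyloxiran-2-yl]methanol
Product: 5 (3R,4Z)-5-iodo-3-methylpent-4-ene-1,3-diol, via alkynediol aluminate 3 (not isolated), via cyclic alkenylalanate 4 (not isolated)
Conditions: NaAlH2(OCH2CH2OMe)2 (3.5 equiv), THF, 0 °C → rt; then I2, THF, −78 → 0 °C
Reagents that add atoms: iodine II
Why: Alkoxide-directed hydride delivery: the primary aluminate opens the 2,3-epoxy alcohol at the CH carbon (1,3-diol-selective, the tertiary C–O bond and its configuration are kept), the freed tertiary alkoxide then directs trans-hydroalumination of the alkyne to a five-membered alkenylalanate, and iodinolysis with retention gives only the Z-vinyl iodide.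

Step 3
Reactants: 5 (3R,4Z)-5-iodo-3-methylpent-4-ene-1,3-diol
Product: 6 (3R,4Z)-3-hydroxy-5-iodo-3-methylpent-4-enal
Conditions: TEMPO (10 mol %), PhI(OAc)2 (1.1 equiv), CH2Cl2, rt; used crude
Reagents that add atoms: none
Why: TEMPO/oxoammonium oxidation takes only the primary alcohol, stops at the aldehyde under nearly neutral conditions (no dehydration of the β-hydroxy aldehyde) and cannot touch the tertiary carbinol or the vinyl iodide.

Step 4
Reactants: 7 ethyl 2-(bromomethyl)prop-2-enoate; 8 triethyl phosphite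
Product: 9 ethyl 2-[(diethoxyphosphoryl)methyl]prop-2-enoate
Conditions: neat, 120 °C, EtBr distilled off
Reagents that add atoms: none
Why: Michaelis–Arbuzov reaction of a reactive allylic bromide, in which direct and allylically transposed attack of phosphorus lead to the same phosphonate.

Step 5
Reactants: 10 methyl 4,4-dimethoxybutanoate
Product: 11 4,4-dimethoxybutanal
Conditions: i-Bu2AlH (1.05 equiv), CH2Cl2, −78 °C; aq. potassium sodium tartrate
Reagents that add atoms: none
Why: Low-temperature half-reduction of an ester: the tetrahedral aluminium hemiacetal is stable at −78 °C and collapses to the aldehyde only on work-up, and the dimethyl acetal is inert to hydride.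

Step 6
Reactants: 9 ethyl 2-[(diethoxyphosphoryl)methyl]prop-2-enoate; 11 4,4-dimethoxybutanal
Product: 13 (3E)-7,7-dimethoxy-2-methylidenehept-3-enoic acid, via dienoate ethyl ester 12 (not isolated)
Conditions: LiN(SiMe3)2, THF, −78 → 0 °C; then LiOH, THF/H2O, 0 °C → rt; 1 M HCl to pH 4 at 0 °C; kept cold and dilute, used at once
Reagents that add atoms: lithium hydroxide [Li+].[OH-]
Why: Horner–Wadsworth–Emmons olefination of the allylic phosphonate gives the E-C6=C7 alkene of the 2-carboxy diene, saponification in the same flask frees the acid without harming the acetal, and the C6 alkyl substituent plus cold handling holds back Diels–Alder dimerisation.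

Step 7
Reactants: 13 (3E)-7,7-dimethoxy-2-methylidenehept-3-enoic acid
Product: 14 (5R)-3-(bromomethyl)-5-(3,3-dimethoxypropyl)furan-2(5H)-one
Conditions: NBS (1.05 equiv), 9-amino(9-deoxy)-epi-quinidine or -epi-quinine N-[3,5-bis(trifluoromethyl)phenyl]urea (10 mol %; pseudo-enantiomer chosen for the (5R) product), toluene/CHCl3, −50 °C, dark
Reagents that add atoms: N-bromosuccinimide O=C1CCC(=O)N1Br
Why: Proposed new method: catalytic enantioselective 1,4-bromolactonisation of a 2-methylene-3-enoic acid, in which the quinuclidine ion-pairs with the carboxylate while the urea activates NBS, Br+ goes to the unhindered terminal methylene C13 (largest HOMO coefficient of a 2-acceptor diene), the developing allyl cation carries its charge at alkyl-substituted C6, and in the favoured s-trans diene conformer the carboxylate lies cis to C6 and closes the five-membered ring on one enantiotopic face, so the C6–O bond, the C6 stereocentre, the C7=C11 alkene and the allylic bromide form in one event (a 1,2-adduct with Br at C7 is only the allylic isomer and would feed the same organozinc in step 8, and the sense of induction is not assigned in advance); the closest known reaction types are organocatalytic 1,4-bromolactonisation of conjugated enynes and 5-endo halolactonisation of β,γ-unsaturated acids.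

Step 8
Reactants: 14 (5R)-3-(bromomethyl)-5-(3,3-dimethoxypropyl)furan-2(5H)-one; 6 (3R,4Z)-3-hydroxy-5-iodo-3-methylpent-4-enal
Product: 16 (4R,5R)-4-[(1S,3R,4Z)-1,3-dihydroxy-5-iodo-3-methylpent-4-en-1-yl]-5-(3,3-dimethoxypropyl)-3-methylideneoxolan-2-one, via allylzinc bromide 15 (not isolated)
Conditions: Zn dust, THF/sat. aq. NH4Cl, 0 °C → rt
Reagents that add atoms: none
Why: Zinc Barbier allylation of a 3-(bromomethyl)butenolide: the allylzinc reacts through its γ-carbon C7 on the face anti to the C6 side chain (6,7-trans lactone, exocyclic methylene formed), and the ring-locked E-type allyl unit in a Zimmerman–Traxler chair gives the 7,8-anti adduct, which is deliberately the 8S (8-epi) alcohol, while vinyl iodide, acetal and free OH tolerate the aqueous medium.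

Step 9
Reactants: 16 (4R,5R)-4-[(1S,3R,4Z)-1,3-dihydroxy-5-iodo-3-methylpent-4-en-1-yl]-5-(3,3-dimethoxypropyl)-3-methylideneoxolan-2-one; 17 angelic acid, (2Z)-2-methylbut-2-enoic acid
Product: 19 (1R,3R,4Z)-3-hydroxy-5-iodo-3-methyl-1-[(2R,3S)-4-methylidene-5-oxo-2-(3-oxopropyl)oxolan-3-yl]pent-4-en-1-yl (2Z)-2-methylbut-2-enoate, via acetal angelate 18 (not isolated)
Conditions: PPh3 (2.5 equiv), DIAD (2.5 equiv), 17 (3 equiv), THF, 0 °C → rt; then 0.5 M aq. HCl, 0 °C
Reagents that add atoms: water O
Why: Mitsunobu reaction: only the secondary C8–OH is activated by the PPh3/DIAD couple (the tertiary C10–OH is inert) and angelate displaces it in an SN2 step, so the C8–O bond of the target forms with inversion (8S → 8R), and because the acid is the nucleophile and its acyl carbon is never activated the Z-angelate cannot drift to tiglate; cold dilute acid then hydrolyses the dimethyl acetal without harming ester, lactone, tertiary carbinol or vinyl iodide.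

Step 10
Reactants: 19 (1R,3R,4Z)-3-hydroxy-5-iodo-3-methyl-1-[(2R,3S)-4-methylidene-5-oxo-2-(3-oxopropyl)oxolan-3-yl]pent-4-en-1-yl (2Z)-2-methylbut-2-enoate
Product: 20 (1R,3R,4Z)-1-{(2R,3S)-2-[(2S)-2-formyl-3-hydroxypropyl]-4-methylidene-5-oxooxolan-3-yl}-3-hydroxy-5-iodo-3-methylpent-4-en-1-yl (2Z)-2-methylbut-2-enoate
Conditions: 37 % aq. HCHO (3 equiv), (R)-α,α-diphenylprolinol trimethylsilyl ether (20 mol %), toluene, NaH2PO4/Na2HPO4 buffer (pH 7), rt
Reagents that add atoms: formaldehyde C=O
Why: Enamine-catalysed cross-aldol (α-hydroxymethylation of an aldehyde): the CPh2(OSiMe3) group of the (R)-catalyst shields one face of the E-enamine so formaldehyde adds to the other and sets C4 as S under catalyst control, and the buffered neutral medium prevents dehydration and epimerisation.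

Step 11
Reactants: 20 (1R,3R,4Z)-1-{(2R,3S)-2-[(2S)-2-formyl-3-hydroxypropyl]-4-methylidene-5-oxooxolan-3-yl}-3-hydroxy-5-iodo-3-methylpent-4-en-1-yl (2Z)-2-methylbut-2-enoate
Product: 22 (1Z,4S,6R,7S,8R,10R)-8-angeloyloxy-3,10,15-trihydroxygermacra-1,11(13)-dien-12,6-olide (both C3 epimers), via alkenylchromium dichloride 21 (not isolated)
Conditions: CrCl2 (8 equiv), NiCl2 (2 mol %), DMSO/THF, 2 mM, rt
Reagents that add atoms: none
Why: Nozaki–Hiyama–Kishi reaction: nickel-catalysed activation of the C–I bond and transmetallation give an alkenylchromium species that adds only to the aldehyde (lactone, angelate, methylene lactone and free OH groups are tolerated), high dilution favours the ten-membered ring, chelation by the C10 oxygen holds the Z geometry, and the new C3 centre need not be controlled because it is oxidised next.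

Step 12
Reactants: 22 (1Z,4S,6R,7S,8R,10R)-8-angeloyloxy-3,10,15-trihydroxygermacra-1,11(13)-dien-12,6-olide (both C3 epimers)
Product: 23 (1Z,4S,6R,7S,8R,10R)-8-angeloyloxy-10,15-dihydroxy-3-oxogermacra-1,11(13)-dien-12,6-olide (target)
Conditions: activated MnO2 (20 equiv), CH2Cl2, rt
Reagents that add atoms: none
Why: MnO2 allylic oxidation converts only the allylic C3 carbinol (both epimers converge on the enone), leaves the primary C15–OH and tertiary C10–OH alone, and its neutral heterogeneous conditions avoid C4 epimerisation, β-elimination and Z/E isomerisation.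

**Compound list**
1 | (2E)-3-methylpent-2-en-4-yn-1-ol | C#C/C(C)=C/CO | starting material
2 | [(2S,3S)-3-ethynyl-3-methyloxiran-2-yl]methanol | OC[C@@H]1O[C@@]1(C)C#C | intermediate
3 | (3R)-3-methylpent-4-yne-1,3-diol, present as its aluminium alkoxide | OCC[C@@](C)(O)C#C | intermediate
4 | sodium cyclic (Z)-alkenylalanate, five-membered O–Al–CH=CH–C ring on the tertiary carbinol carbon (primary oxygen drawn protonated) | C[C@]1(CCO)O[Al-](OCCOC)(OCCOC)C=C1.[Na+] | intermediate
5 | (3R,4Z)-5-iodo-3-methylpent-4-ene-1,3-diol | OCC[C@@](C)(O)/C=C\I | intermediate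
6 | (3R,4Z)-3-hydroxy-5-iodo-3-methylpent-4-enal | O=CC[C@@](C)(O)/C=C\I | intermediate
7 | ethyl 2-(bromomethyl)prop-2-enoate | C=C(CBr)C(=O)OCC | starting material
8 | triethyl phosphite | CCOP(OCC)OCC | starting material
9 | ethyl 2-[(diethoxyphosphoryl)methyl]prop-2-enoate | C=C(CP(=O)(OCC)OCC)C(=O)OCC | intermediate
10 | methyl 4,4-dimethoxybutanoate | COC(=O)CCC(OC)OC | starting material
11 | 4,4-dimethoxybutanal | O=CCCC(OC)OC | intermediate
12 | ethyl (3E)-7,7-dimethoxy-2-methylidenehept-3-enoate | C=C(/C=C/CCC(OC)OC)C(=O)OCC | intermediate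
13 | (3E)-7,7-dimethoxy-2-methylidenehept-3-enoic acid | C=C(/C=C/CCC(OC)OC)C(=O)O | intermediate
14 | (5R)-3-(bromomethyl)-5-(3,3-dimethoxypropyl)furan-2(5H)-one | O=C1O[C@H](CCC(OC)OC)C=C1CBr | intermediate
15 | {[(5R)-5-(3,3-dimethoxypropyl)-2-oxo-2,5-dihydrofuran-3-yl]methyl}zinc bromide | O=C1O[C@H](CCC(OC)OC)C=C1C[Zn]Br | intermediate
16 | (4R,5R)-4-[(1S,3R,4Z)-1,3-dihydroxy-5-iodo-3-methylpent-4-en-1-yl]-5-(3,3-dimethoxypropyl)-3-methylideneoxolan-2-one (6,7-trans, 8-epi) | C=C1C(=O)O[C@H](CCC(OC)OC)[C@H]1[C@@H](O)C[C@@](C)(O)/C=C\I | intermediate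
17 | angelic acid, (2Z)-2-methylbut-2-enoic acid | C/C=C(/C)C(=O)O | starting material
18 | (1R,3R,4Z)-1-[(2R,3S)-2-(3,3-dimethoxypropyl)-4-methylidene-5-oxooxolan-3-yl]-3-hydroxy-5-iodo-3-methylpent-4-en-1-yl (2Z)-2-methylbut-2-enoate | C=C1C(=O)O[C@H](CCC(OC)OC)[C@H]1[C@H](OC(=O)/C(C)=C\C)C[C@@](C)(O)/C=C\I | intermediate
19 | (1R,3R,4Z)-3-hydroxy-5-iodo-3-methyl-1-[(2R,3S)-4-methylidene-5-oxo-2-(3-oxopropyl)oxolan-3-yl]pent-4-en-1-yl (2Z)-2-methylbut-2-enoate | C=C1C(=O)O[C@H](CCC=O)[C@H]1[C@H](OC(=O)/C(C)=C\C)C[C@@](C)(O)/C=C\I | intermediate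
20 | (1R,3R,4Z)-1-{(2R,3S)-2-[(2S)-2-formyl-3-hydroxypropyl]-4-methylidene-5-oxooxolan-3-yl}-3-hydroxy-5-iodo-3-methylpent-4-en-1-yl (2Z)-2-methylbut-2-enoate | C=C1C(=O)O[C@H](C[C@@H](CO)C=O)[C@H]1[C@H](OC(=O)/C(C)=C\C)C[C@@](C)(O)/C=C\I | intermediate
21 | (Z)-alkenylchromium dichloride derived from 20 (CrCl2 in place of iodine) | C=C1C(=O)O[C@H](C[C@@H](CO)C=O)[C@H]1[C@H](OC(=O)/C(C)=C\C)C[C@@](C)(O)/C=C\[Cr](Cl)Cl | intermediate
22 | (1Z,4S,6R,7S,8R,10R)-8-angeloyloxy-3,10,15-trihydroxygermacra-1,11(13)-dien-12,6-olide, both C3 epimers | C=C1C(=O)O[C@@H]2C[C@@H](CO)C(O)/C=C\[C@](C)(O)C[C@@H](OC(=O)/C(C)=C\C)[C@@H]12 | intermediate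
23 | (1Z,4S,6R,7S,8R,10R)-8-angeloyloxy-10,15-dihydroxy-3-oxogermacra-1,11(13)-dien-12,6-olide (CNP0219400.1) | C=C1C(=O)O[C@@H]2C[C@@H](CO)C(=O)/C=C\[C@](C)(O)C[C@@H](OC(=O)/C(C)=C\C)[C@@H]12 | target

**Step count and risks**

Total step count: 12. Longest linear sequence: 8 steps (5, 6, 7, 8, 9, 10, 11, 12). The branches from 1 and from 7 are equally long.

**Step 7, the new bromolactonisation.**
- Risks: bromine attack on the C6=C7 alkene with poor facial control, low ee, and dimerisation of the diene acid.
- The fallback uses known chemistry and builds the lactone by C–C bond formation instead. It sets out from aldehyde 11 and bromide 7.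
- An enantioselective chromium-catalysed 2-(alkoxycarbonyl)allylation with lactonisation on acidic work-up gives the α-methylene lactone (5R)-5-(3,3-dimethoxypropyl)-3-methylideneoxolan-2-one F1. Conditions: CrCl2 cat., chiral carbazole-bis(oxazoline) ligand, Mn powder, Me3SiCl.
- Br2 in CH2Cl2 at 0 °C adds across the exocyclic alkene to give (5R)-3-bromo-3-(bromomethyl)-5-(3,3-dimethoxypropyl)oxolan-2-one F2.
- Et3N then removes HBr towards C7, and the route is rejoined at 14.

**Step 9, the Mitsunobu inversion.**
- Risks: SN2 at a carbinol flanked by the branched C7, so elimination or no reaction.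
- The fallback replaces alkyl C–O substitution by redox inversion and acyl transfer. It sets out from 16.
- Dess–Martin periodinane oxidises only the secondary carbinol to the β-hydroxy ketone (4S,5R)-5-(3,3-dimethoxypropyl)-4-[(3R,4Z)-3-hydroxy-5-iodo-3-methylpent-4-enoyl]-3-methylideneoxolan-2-one F3.
- Me4NBH(OAc)3 in MeCN/AcOH at −30 °C delivers hydride from boron bound to the C10 oxygen, with the larger iodovinyl group equatorial. This gives the 1,3-anti diol (4R,5R)-4-[(1R,3R,4Z)-1,3-dihydroxy-5-iodo-3-methylpent-4-en-1-yl]-5-(3,3-dimethoxypropyl)-3-methylideneoxolan-2-one F4.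
- The secondary OH of F4 is acylated with the mixed anhydride of 17 and 2,4,6-trichlorobenzoyl chloride (Et3N, toluene, 80 °C), conditions that keep angelates Z. The route is rejoined at 18, which is hydrolysed to 19 as in step 9.

**Step 11, the ten-membered ring closure.**
- Risks: oligomerisation, and loss of Z geometry at the alkenylchromium stage.
- The fallback closes the ring at C1=C2 by metathesis instead of at C2–C3. It sets out from 20.
- Pd(PPh3)4 with HCO2H/Et3N replaces iodine by hydrogen to give the vinyl carbinol (1R,3R)-1-{(2R,3S)-2-[(2S)-2-formyl-3-hydroxypropyl]-4-methylidene-5-oxooxolan-3-yl}-3-hydroxy-3-methylpent-4-en-1-yl (2Z)-2-methylbut-2-enoate F5.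
- Intermolecular CrCl2/NiCl2 coupling with excess vinyl iodide adds a vinyl group to the aldehyde. This gives the bis(allylic alcohol) (1R,3R)-3-hydroxy-1-{(2R,3S)-2-[(2S)-3-hydroxy-2-(hydroxymethyl)pent-4-en-1-yl]-4-methylidene-5-oxooxolan-3-yl}-3-methylpent-4-en-1-yl (2Z)-2-methylbut-2-enoate F6.
- The first-generation Grubbs catalyst RuCl2(PCy3)2(=CHPh) (CH2Cl2, 1 mM, reflux) does not engage the 1,1-disubstituted methylene lactone or the angelate. It closes the medium ring to the Z-alkene, and the route is rejoined at 22.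

**Further compounds**
F1 | step 7 | (5R)-5-(3,3-dimethoxypropyl)-3-methylideneoxolan-2-one | O=C1O[C@H](CCC(OC)OC)CC1=C
F2 | step 7 | (5R)-3-bromo-3-(bromomethyl)-5-(3,3-dimethoxypropyl)oxolan-2-one (C3 epimers) | O=C1O[C@H](CCC(OC)OC)CC1(Br)CBr
F3 | step 9 | (4S,5R)-5-(3,3-dimethoxypropyl)-4-[(3R,4Z)-3-hydroxy-5-iodo-3-methylpent-4-enoyl]-3-methylideneoxolan-2-one | C=C1C(=O)O[C@H](CCC(OC)OC)[C@H]1C(=O)C[C@@](C)(O)/C=C\I
F4 | step 9 | (4R,5R)-4-[(1R,3R,4Z)-1,3-dihydroxy-5-iodo-3-methylpent-4-en-1-yl]-5-(3,3-dimethoxypropyl)-3-methylideneoxolan-2-one | C=C1C(=O)O[C@H](CCC(OC)OC)[C@H]1[C@H](O)C[C@@](C)(O)/C=C\I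
F5 | step 11 | (1R,3R)-1-{(2R,3S)-2-[(2S)-2-formyl-3-hydroxypropyl]-4-methylidene-5-oxooxolan-3-yl}-3-hydroxy-3-methylpent-4-en-1-yl (2Z)-2-methylbut-2-enoate | C=C1C(=O)O[C@H](C[C@@H](CO)C=O)[C@H]1[C@H](OC(=O)/C(C)=C\C)C[C@@](C)(O)C=C
F6 | step 11 | (1R,3R)-3-hydroxy-1-{(2R,3S)-2-[(2S)-3-hydroxy-2-(hydroxymethyl)pent-4-en-1-yl]-4-methylidene-5-oxooxolan-3-yl}-3-methylpent-4-en-1-yl (2Z)-2-methylbut-2-enoate (carbinol epimers) | C=C1C(=O)O[C@H](C[C@@H](CO)C(O)C=C)[C@H]1[C@H](OC(=O)/C(C)=C\C)C[C@@](C)(O)C=C
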